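**Retrosynthetic overview**
- The target comes from acid removal of six MOM ethers from a (2S)-flavanone–flavone biaryl.
- The flavanone C-ring is closed second to last by an enantioselective 6-endo oxa-Michael addition of a 2'-hydroxychalcone, the bond that chalcone isomerase makes. Only one phenol is free, so only the 6-linked flavanone can form.
- That chalcone comes from KOH ring opening of a racemic 6-(flavon-8-yl)flavanone, made by Suzuki coupling of a 6-iodoflavanone with a flavone 8-boronate.
- Both iodides come from NIS iodination steered by O-5: free 5-OH gives C-6 (naringenin half), 5-OMOM gives C-8 (apigenin half).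
- Ring order: the flavone C-ring is bought with apigenin. The C-ring of cheap racemic naringenin masks the future ring oxygen, is opened after the coupling and is re-formed under catalyst control.

Assumption: the SMILES defines only C-2 (S); the hindered 6–8'' biaryl axis is undefined, so it is not controlled (10 is racemic about the axis, 11 and 12 are 2S with both axial forms).

**Step 1**
Reactants: 1 (±)-naringenin
Product: 2 racemic 5-hydroxy-7-(methoxymethoxy)-2-[4-(methoxymethoxy)phenyl]chroman-4-one
Conditions: MOMCl (2.3 eq), i-Pr2NEt (3 eq), DMF–CH2Cl2, 0 °C → rt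
Reagents that add atoms: chloromethyl methyl ether (MOMCl), COCCl
Why: Phenol O-alkylation (MOM ether formation); the 7- and 4'-OH react, while the 5-OH, hydrogen-bonded to C-4=O, does not under amine base, and the ring stays closed.

**Step 2**
Reactants: 2 racemic 7,4'-bis-MOM naringenin
Product: 3 racemic 5-hydroxy-6-iodo-7-(methoxymethoxy)-2-[4-(methoxymethoxy)phenyl]chroman-4-one
Conditions: NIS (1.0 eq), DMF, 0 °C → rt, dark
Reagents that add atoms: N-iodosuccinimide (NIS), O=C1CCC(=O)N1I
Why: Electrophilic aromatic iodination; with the 5-OH free, NIS iodinates 5-hydroxy-7-alkoxyflavonoids ortho to the chelated phenol (C-6, para to the ring oxygen), under neutral conditions that spare the MOM ethers.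

**Step 3**
Reactants: 3 racemic 6-iodo-5-hydroxyflavanone
Product: 4 racemic 6-iodo-5,7-bis(methoxymethoxy)-2-[4-(methoxymethoxy)phenyl]chroman-4-one
Conditions: NaH (1.05 eq), DMF–THF, −20 °C, 10 min; MOMCl (1.3 eq), −20 → 0 °C
Reagents that add atoms: chloromethyl methyl ether (MOMCl), COCCl
Why: Phenoxide O-alkylation; one equivalent of NaH takes only the phenol proton and MOMCl caps it before C-3 can be enolised (E1cB ring opening), and this cap is what later leaves the former ring oxygen as the only free phenol.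

**Step 4**
Reactants: 5 apigenin
Product: 6 5,7-bis(methoxymethoxy)-2-[4-(methoxymethoxy)phenyl]-4H-chromen-4-one
Conditions: NaH (4 eq), MOMCl (4 eq), DMF, 0 °C → rt
Reagents that add atoms: chloromethyl methyl ether (MOMCl), COCCl
Why: Exhaustive phenoxide O-alkylation; NaH is needed for the chelated 5-OH, and the aromatic pyranone cannot ring-open.

**Step 5**
Reactants: 6 tri-MOM apigenin
Product: 7 8-iodo-5,7-bis(methoxymethoxy)-2-[4-(methoxymethoxy)phenyl]-4H-chromen-4-one
Conditions: NIS (1.2 eq), DMF, 25 → 50 °C, dark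
Reagents that add atoms: N-iodosuccinimide (NIS), O=C1CCC(=O)N1I
Why: Electrophilic aromatic iodination; with O-5 alkylated the same reagent goes to C-8 (between 7-O and the ring oxygen, less hindered than C-6), the known complement of step 2.

**Step 6**
Reactants: 7 8-iodo-tri-MOM apigenin (1.3 eq), 4 racemic 6-iodo-tri-MOM naringenin (1.0 eq)
Product: 10 (E)-2'-hydroxychalcone carrying the tri-MOM flavon-8-yl group at C-5' (hexa-MOM), via flavone 8-pinacolboronate 8 (not isolated), via racemic 6-(flavon-8-yl)flavanone 9 (not isolated)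
Conditions: Pd(OAc)2 (5 mol%), SPhos (10 mol%), HBpin, Et3N, dioxane, 80 °C; then aq K3PO4, 4, 95 °C; then KOH, MeOH–THF, 25 °C; AcOH to pH 6
Reagents that add atoms: none
Why: Masuda borylation, then Suzuki–Miyaura coupling with Pd/SPhos (a ligand suited to tetra-ortho-oxygenated biaryls), then E1cB retro-oxa-Michael opening in KOH, which gathers closed and partly opened coupled material into one chalcone phenoxide whose only free phenol is the former ring oxygen.

**Step 7**
Reactants: 10 chalcone–flavone hexa-MOM ether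
Product: 11 (2S)-5,7-bis(methoxymethoxy)-2-[4-(methoxymethoxy)phenyl]-6-{5,7-bis(methoxymethoxy)-2-[4-(methoxymethoxy)phenyl]-4-oxo-4H-chromen-8-yl}chroman-4-one
Conditions: tert-leucine-derived bifunctional iminophosphorane–thiourea catalyst (BIMP, P-aryl = 4-MeOC6H4, 10 mol%), toluene, −20 °C, 24–48 h; AcOH quench
Reagents that add atoms: none
Why: Proposed new method: the iminophosphorane deprotonates the 2'-OH to a chiral iminophosphoranium–phenoxide ion pair while the thiourea hydrogen-bonds the enone carbonyl, so O adds to one face of the (E)-enone in a 6-endo oxa-Michael addition that sets C-2 under catalyst control, as chalcone isomerase does with a 2'-oxyanion and a hydrogen-bonded ketone; the closest known reactions are BIMP-catalysed intramolecular oxa-Michael additions to unsaturated esters and amides, and cinchona–thiourea or cinchona ion-pair cyclisations of 2'-hydroxychalcones to flavanones; the weakly acidic product is not re-opened at −20 °C, so the closure is kinetic; the sense of induction cannot be predicted, so the catalyst enantiomer (from L- or D-tert-leucine) that gives 2S is fixed in a pilot run by CD (2S-flavanones: positive near 330 nm, negative near 290 nm).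

**Step 8**
Reactants: 11 (2S)-hexa-MOM flavanone–flavone
Product: 12 target, (2S)-naringenin-(6→8'')-apigenin
Conditions: HCl (1.25 M in MeOH), THF, 0 → 30 °C
Reagents that add atoms: none
Why: Acid-catalysed acetal cleavage (transacetalisation to dimethoxymethane); flavanones racemise by base-mediated ring opening, not in dilute acid at this temperature, and no base is used after step 7, so C-2 stays S.

**Compound list**
1 | (±)-naringenin, racemic 5,7-dihydroxy-2-(4-hydroxyphenyl)chroman-4-one | O=C1CC(c2ccc(O)cc2)Oc2cc(O)cc(O)c12 | starting material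
2 | racemic 5-hydroxy-7-(methoxymethoxy)-2-[4-(methoxymethoxy)phenyl]chroman-4-one | O=C1CC(c2ccc(OCOC)cc2)Oc2cc(OCOC)cc(O)c12 | intermediate
3 | racemic 5-hydroxy-6-iodo-7-(methoxymethoxy)-2-[4-(methoxymethoxy)phenyl]chroman-4-one | O=C1CC(c2ccc(OCOC)cc2)Oc2cc(OCOC)c(I)c(O)c12 | intermediate
4 | racemic 6-iodo-5,7-bis(methoxymethoxy)-2-[4-(methoxymethoxy)phenyl]chroman-4-one | O=C1CC(c2ccc(OCOC)cc2)Oc2cc(OCOC)c(I)c(OCOC)c12 | intermediate
5 | apigenin, 5,7-dihydroxy-2-(4-hydroxyphenyl)-4H-chromen-4-one | O=c1cc(-c2ccc(O)cc2)oc2cc(O)cc(O)c12 | starting material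
6 | 5,7-bis(methoxymethoxy)-2-[4-(methoxymethoxy)phenyl]-4H-chromen-4-one | O=c1cc(-c2ccc(OCOC)cc2)oc2cc(OCOC)cc(OCOC)c12 | intermediate
7 | 8-iodo-5,7-bis(methoxymethoxy)-2-[4-(methoxymethoxy)phenyl]-4H-chromen-4-one | O=c1cc(-c2ccc(OCOC)cc2)oc2c(I)c(OCOC)cc(OCOC)c12 | intermediate
8 | 5,7-bis(methoxymethoxy)-2-[4-(methoxymethoxy)phenyl]-8-(4,4,5,5-tetramethyl-1,3,2-dioxaborolan-2-yl)-4H-chromen-4-one | O=c1cc(-c2ccc(OCOC)cc2)oc2c(B3OC(C)(C)C(C)(C)O3)c(OCOC)cc(OCOC)c12 | intermediate (not isolated)
9 | racemic (at C-2) 5,7-bis(methoxymethoxy)-2-[4-(methoxymethoxy)phenyl]-6-{5,7-bis(methoxymethoxy)-2-[4-(methoxymethoxy)phenyl]-4-oxo-4H-chromen-8-yl}chroman-4-one | O=C1CC(c2ccc(OCOC)cc2)Oc2cc(OCOC)c(-c3c(OCOC)cc(OCOC)c4c(=O)cc(-c5ccc(OCOC)cc5)oc34)c(OCOC)c12 | intermediate (not isolated)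
10 | (E)-1-[6-hydroxy-2,4-bis(methoxymethoxy)-3-{5,7-bis(methoxymethoxy)-2-[4-(methoxymethoxy)phenyl]-4-oxo-4H-chromen-8-yl}phenyl]-3-[4-(methoxymethoxy)phenyl]prop-2-en-1-one | O=C(/C=C/c1ccc(OCOC)cc1)c1c(O)cc(OCOC)c(-c2c(OCOC)cc(OCOC)c3c(=O)cc(-c4ccc(OCOC)cc4)oc23)c1OCOC | intermediate
11 | (2S)-5,7-bis(methoxymethoxy)-2-[4-(methoxymethoxy)phenyl]-6-{5,7-bis(methoxymethoxy)-2-[4-(methoxymethoxy)phenyl]-4-oxo-4H-chromen-8-yl}chroman-4-one | O=C1C[C@@H](c2ccc(OCOC)cc2)Oc2cc(OCOC)c(-c3c(OCOC)cc(OCOC)c4c(=O)cc(-c5ccc(OCOC)cc5)oc34)c(OCOC)c12 | intermediate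
12 | (2S)-5,7-dihydroxy-2-(4-hydroxyphenyl)-6-[5,7-dihydroxy-2-(4-hydroxyphenyl)-4-oxo-4H-chromen-8-yl]chroman-4-one | O=C1C[C@@H](c2ccc(O)cc2)Oc2cc(O)c(-c3c(O)cc(O)c4c(=O)cc(-c5ccc(O)cc5)oc34)c(O)c21 | target

**Step count and risks**
Total: 8 steps. Longest linear sequence: 6 steps (steps 1, 2, 3, 6, 7, 8, from 1 to 12); steps 4 and 5 form the second branch.

Most at risk is step 7. The enantioselective closure of an unactivated 2'-hydroxychalcone is not established at high ee, and the sense of induction has to be found by experiment. The fallback sets out from 10. The ring is closed without stereocontrol (NaOAc, EtOH, 70 °C) to racemic 9. This is resolved kinetically by asymmetric transfer hydrogenation (RuCl(p-cymene)[(R,R)-TsDPEN], HCO2H/Et3N, CH2Cl2, 25 °C, to about 55% conversion). The 2R ketone is reduced to the cis-(2R,4R)-flavan-4-ol F1; the flavone carbonyl, a vinylogous ester, is left alone. The unreacted 2S ketone is 11 (at most 50%), where the route is rejoined.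

Second is step 6. The 2,6-dioxygenated boronate 8 can protodeboronate before the slow tetra-ortho coupling, and hot aqueous base can damage the chalcone. The fallback sets out from 7. Zn dust and LiCl in THF at 50 °C insert into the C–I bond to give the arylzinc iodide F2. Negishi coupling of this with 4 (Pd(OAc)2, SPhos, THF, 60 °C) needs no base and gives 9, which is isolated this time. KOH in MeOH–THF then opens 9 to 10, where the route is rejoined.

Third is step 3. The 5-OH is chelated and hindered by iodine, and any excess base can open the flavanone, which would lose the distinction between the two ortho oxygens. The fallback sets out from 3. NaBH4 (MeOH–THF, 0 °C) reduces the ketone to the flavan-4-ol F3, which has no β-aryloxy ketone and no chelated phenol. K2CO3 and MOMCl in acetone then alkylate only the phenol to give the 5-O-MOM flavan-4-ol F4. Dess–Martin periodinane (NaHCO3, CH2Cl2) re-oxidises the benzylic alcohol to 4, where the route is rejoined.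

**Further compounds**
F1 | step 7 | (2R,4R)-4-hydroxy-5,7-bis(methoxymethoxy)-2-[4-(methoxymethoxy)phenyl]-6-{5,7-bis(methoxymethoxy)-2-[4-(methoxymethoxy)phenyl]-4-oxo-4H-chromen-8-yl}chromane | O[C@@H]1C[C@H](c2ccc(OCOC)cc2)Oc2cc(OCOC)c(-c3c(OCOC)cc(OCOC)c4c(=O)cc(-c5ccc(OCOC)cc5)oc34)c(OCOC)c12
F2 | step 6 | {5,7-bis(methoxymethoxy)-2-[4-(methoxymethoxy)phenyl]-4-oxo-4H-chromen-8-yl}zinc iodide | O=c1cc(-c2ccc(OCOC)cc2)oc2c([Zn]I)c(OCOC)cc(OCOC)c12
F3 | step 3 | racemic 6-iodo-7-(methoxymethoxy)-2-[4-(methoxymethoxy)phenyl]chromane-4,5-diol (C-4 epimers not separated) | OC1CC(c2ccc(OCOC)cc2)Oc2cc(OCOC)c(I)c(O)c12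
F4 | step 3 | racemic 6-iodo-5,7-bis(methoxymethoxy)-2-[4-(methoxymethoxy)phenyl]chroman-4-ol (C-4 epimers not separated) | OC1CC(c2ccc(OCOC)cc2)Oc2cc(OCOC)c(I)c(OCOC)c12
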